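**Retrosynthetic overview**

- The five methyl groups come off last. Before that, the C1–pyranone bond is made by nickel-catalysed decarboxylative coupling of a C1 carboxyl (as its redox-active ester) with methyl 4-bromo-2-oxo-2H-pyran-6-carboxylate, trans to the C2 ester.
- Feature used: in ring B the C1–C2 bond joins a carbon that is alpha to a carboxyl (C1) to the end of the C2–C3=C4 allyl unit, and C4 is benzylic on ring A. An isochroman-3-one fused to ring A that carries the (Z)-butenedioate on its carbinol carbon (future C4) therefore maps onto ring B.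
- Key disconnection: Ireland–Claisen [3,3] shift of the lactone silyl ketene acetal. It makes C1–C2, breaks the lactone O–C4 bond, creates C3=C4, closes ring B and passes the carbinol configuration on to C2.
- The lactone comes from homoveratric acid: ester, ortho-formylation, enantioselective alkynylation with lactonisation, desilylation, and oxidative bis-methoxycarbonylation of the alkyne to the (Z)-diester.
- Ring order: ring A is bought; the lactone ring is temporary; ring B forms in the key step; the pyranone ring is made in a two-step branch from methyl acetoacetate and dimethyl oxalate and joined at C1.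

Key step: step 6

Remark on numbering: C1–C4 are the positions of the 1,2-dihydronaphthalene of the target; ring A is the oxygenated benzo ring, ring B the partly saturated ring.

Assumption: the (S,S)-ProPhenol/Me2Zn catalyst of step 3 is taken to deliver the alkynyl group to the Si face of the aldehyde; if the opposite sense is found, the (R,R)-ligand is used with no other change.

**Route**

Step 1
Reactants: 1 homoveratric acid
Product: 2 methyl (3,4-dimethoxyphenyl)acetate
Conditions: MeOH, H2SO4 (cat.), reflux
Reagents that add atoms: methanol, CO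
Why: Fischer esterification driven by excess methanol; no stereocentre is involved.

Step 2
Reactants: 2 methyl (3,4-dimethoxyphenyl)acetate
Product: 3 methyl 2-(2-formyl-4,5-dimethoxyphenyl)acetate
Conditions: Cl2CHOMe, TiCl4, CH2Cl2, −10 → 0 °C; then ice-water
Reagents that add atoms: dichloromethyl methyl ether, COC(Cl)Cl; water, O
Why: Rieche formylation (electrophilic aromatic substitution) should go to the free position para to a methoxy group and ortho to the side chain, the most activated and least hindered site of the homoveratrate ring.

Step 3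
Reactants: 3 methyl 2-(2-formyl-4,5-dimethoxyphenyl)acetate; 4 trimethylsilylacetylene
Product: 6 (1R)-6,7-dimethoxy-1-[(trimethylsilyl)ethynyl]isochroman-3-one, via propargylic alcohol 5 (not isolated)
Conditions: (S,S)-ProPhenol (20 mol%), Me2Zn (3 equiv), Ph3PO (40 mol%), PhMe, 4 °C; aq NH4Cl; then PPTS (cat.), PhMe, 50 °C
Reagents that add atoms: none
Why: Zinc–ProPhenol-catalysed enantioselective alkynylation of an aryl aldehyde sets the carbinol centre by delivery of the alkynylzinc to the Si face within the chiral dinuclear zinc pocket, and the alcohol then closes the six-membered lactone on the ortho ester by mild acid-catalysed transesterification.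

Step 4
Reactants: 6 (1R)-6,7-dimethoxy-1-[(trimethylsilyl)ethynyl]isochroman-3-one
Product: 7 (1S)-1-ethynyl-6,7-dimethoxyisochroman-3-one
Conditions: Bu4NF, AcOH, THF, 0 °C
Reagents that add atoms: none
Why: Fluoride-induced protodesilylation of the alkynylsilane, buffered with acetic acid so that the lactone and the carbinol centre are untouched; the descriptor changes from R to S only because ethynyl ranks below the aryl group.

Step 5
Reactants: 7 (1S)-1-ethynyl-6,7-dimethoxyisochroman-3-one
Product: 8 dimethyl (2Z)-2-[(1R)-6,7-dimethoxy-3-oxoisochroman-1-yl]but-2-enedioate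
Conditions: PdI2 (2 mol%), KI (20 mol%), CO (32 atm) and air (8 atm), MeOH–dioxane, 40 °C
Reagents that add atoms: carbon monoxide, [C-]#[O+]; methanol, CO
Why: Oxidative dialkoxycarbonylation of a terminal alkyne: syn addition of a Pd–CO2Me unit across the triple bond, CO insertion and methanolysis put both new esters on the same side, which should give the (Z)-diester with the lactone carbon trans to the terminal ester, while air reoxidises the palladium.

Step 6
Reactants: 8 dimethyl (2Z)-2-[(1R)-6,7-dimethoxy-3-oxoisochroman-1-yl]but-2-enedioate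
Product: 11 (1R,2S)-6,7-dimethoxy-2,3-bis(methoxycarbonyl)-1,2-dihydronaphthalene-1-carboxylic acid, via silyl ketene acetal 9 (not isolated), via trimethylsilyl ester 10 (not isolated)
Conditions: Me3SiCl, Et3N, LiN(SiMe3)2, THF, −78 °C; PhMe, 90 °C; 1 M HCl, THF, 0 °C
Reagents that add atoms: none
Why: LiN(SiMe3)2 should remove a proton from the benzylic lactone methylene, the kinetically most accessible carbonyl-activated C–H, with Me3SiCl already present, so that the cyclic O-silyl ketene acetal 9 forms before the enolate can add to the diester or the proton at the carbinol carbon can exchange. On warming, 9 undergoes a concerted suprafacial [3,3]-sigmatropic shift (Ireland–Claisen rearrangement of an alkenyl lactone, the known change of such lactones into cycloalkenecarboxylic acids): the C1–C2 bond forms between the ketene acetal carbon and the ester-bearing alkene terminus, the lactone O–C4 bond breaks and the C3=C4 double bond appears. Ring B closes in this sigmatropic mode, the six-membered lactone being traded for a six-membered carbocycle through a boat-shaped, bicyclo[2.2.2]octane-like array, the only geometry that the ortho-phenylene tether allows. C1 is set by the tether, because the new bond forms on the lactone face that carries the alkenyl group; C2 is set by chirality transfer from the (R)-carbinol, because the breaking C–O and forming C–C bonds lie on the same face of the allyl unit and the (Z)-geometry puts the C2 hydrogen under the arene and the C2 ester outside the boat, which gives (1R,2S) with the C1 and C2 carboxyl groups cis. The step needs site-selective enolisation and a concerted course, and the in situ silyl trap at −78 °C and the neutral silyl ketene acetal should secure both. Mild acid hydrolysis of silyl ester 10 frees acid 11 without base, so the labile C2–H is not exchanged.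

Step 7
Reactants: 11 (1R,2S)-6,7-dimethoxy-2,3-bis(methoxycarbonyl)-1,2-dihydronaphthalene-1-carboxylic acid
Product: 12 1-(1,3-dioxoisoindolin-2-yl) 2,3-dimethyl (1R,2S)-6,7-dimethoxy-1,2-dihydronaphthalene-1,2,3-tricarboxylate
Conditions: N-hydroxyphthalimide, DIC, DMAP (cat.), CH2Cl2, 0 → 23 °C
Reagents that add atoms: N-hydroxyphthalimide, O=C1c2ccccc2C(=O)N1O
Why: Carbodiimide-mediated (Steglich-type) esterification gives the redox-active ester under nearly neutral conditions that leave C2 alone; any epimerisation at C1 is without consequence because C1 becomes planar in step 10.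

Step 8
Reactants: 13 methyl acetoacetate; 14 dimethyl oxalate
Product: 16 methyl 4-hydroxy-2-oxo-2H-pyran-6-carboxylate, via dioxo diester 15 (not isolated)
Conditions: NaH, then n-BuLi, THF, 0 °C; 14, −78 → 0 °C; aq HCl; then TsOH·H2O (cat.), PhMe, reflux
Reagents that add atoms: none
Why: Acylation of the acetoacetate dianion at its terminal carbon by the oxalate (Claisen condensation) gives the 3,5-dioxo ester pattern, and the enol of the oxalyl ketone then closes on the acetoacetate ester under acid (enol lactonisation) to the 4-hydroxy-2-pyranone.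

Step 9
Reactants: 16 methyl 4-hydroxy-2-oxo-2H-pyran-6-carboxylate
Product: 17 methyl 4-bromo-2-oxo-2H-pyran-6-carboxylate
Conditions: Bu4NBr, P2O5, PhMe, 100 °C
Reagents that add atoms: tetrabutylammonium bromide, CCCC[N+](CCCC)(CCCC)CCCC.[Br-]
Why: Deoxybromination of a vinylogous carboxylic acid: phosphorylation of the 4-hydroxyl by P2O5 and addition–elimination of bromide at C4, as practised on 4-hydroxy-6-methyl-2-pyranone.

Step 10
Reactants: 12 1-(1,3-dioxoisoindolin-2-yl) 2,3-dimethyl (1R,2S)-6,7-dimethoxy-1,2-dihydronaphthalene-1,2,3-tricarboxylate; 17 methyl 4-bromo-2-oxo-2H-pyran-6-carboxylate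
Product: 18 dimethyl (1R,2S)-6,7-dimethoxy-1-[6-(methoxycarbonyl)-2-oxo-2H-pyran-4-yl]-1,2-dihydronaphthalene-2,3-dicarboxylate
Conditions: NiBr2·diglyme (10 mol%), 4,4′-di-tert-butyl-2,2′-bipyridine (12 mol%), TDAE, Me3SiBr, NaI, DMA, −5 → 5 °C
Reagents that add atoms: none
Why: Nickel-catalysed reductive decarboxylative alkenylation of a benzylic N-acyloxyphthalimide with an alkenyl bromide (cross-electrophile coupling): the planar benzylic C1 radical left after loss of CO2 and phthalimide is taken up by the pyranonyl–nickel species and the C–C bond should form on the face opposite the pseudoaxial C2 ester, which sets (1R) with the pyranone trans to C2, while the base-free medium leaves the C2–H untouched.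

Step 11
Reactants: 18 dimethyl (1R,2S)-6,7-dimethoxy-1-[6-(methoxycarbonyl)-2-oxo-2H-pyran-4-yl]-1,2-dihydronaphthalene-2,3-dicarboxylate
Product: 19 (1R,2S)-1-(6-carboxy-2-oxo-2H-pyran-4-yl)-6,7-dihydroxy-1,2-dihydronaphthalene-2,3-dicarboxylic acid
Conditions: BBr3 (excess), CH2Cl2, −78 → 23 °C; then H2O
Reagents that add atoms: none
Why: Lewis-acid dealkylation by BBr3 should cleave the two aryl methyl ethers cold and, with excess reagent at room temperature, the three methyl esters by alkyl–oxygen fission through acyloxyboranes, so that no base touches the pyranone lactone, the labile C1 and C2 centres or the styrenic double bond.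

**Compound list**

1 | homoveratric acid | COc1ccc(CC(=O)O)cc1OC | starting material
2 | methyl (3,4-dimethoxyphenyl)acetate | COC(=O)Cc1ccc(OC)c(OC)c1 | intermediate
3 | methyl 2-(2-formyl-4,5-dimethoxyphenyl)acetate | COC(=O)Cc1cc(OC)c(OC)cc1C=O | intermediate
4 | trimethylsilylacetylene | C#C[Si](C)(C)C | starting material
5 | methyl 2-{2-[(1R)-1-hydroxy-3-(trimethylsilyl)prop-2-yn-1-yl]-4,5-dimethoxyphenyl}acetate | COC(=O)Cc1cc(OC)c(OC)cc1[C@@H](O)C#C[Si](C)(C)C | intermediate
6 | (1R)-6,7-dimethoxy-1-[(trimethylsilyl)ethynyl]isochroman-3-one | O=C1Cc2cc(OC)c(OC)cc2[C@@H](O1)C#C[Si](C)(C)C | intermediate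
7 | (1S)-1-ethynyl-6,7-dimethoxyisochroman-3-one | O=C1Cc2cc(OC)c(OC)cc2[C@@H](O1)C#C | intermediate
8 | dimethyl (2Z)-2-[(1R)-6,7-dimethoxy-3-oxoisochroman-1-yl]but-2-enedioate | O=C1Cc2cc(OC)c(OC)cc2[C@@H](O1)/C(C(=O)OC)=C/C(=O)OC | intermediate
9 | dimethyl (2Z)-2-[(1R)-6,7-dimethoxy-3-[(trimethylsilyl)oxy]-1H-isochromen-1-yl]but-2-enedioate | C[Si](C)(C)OC1=Cc2cc(OC)c(OC)cc2[C@@H](O1)/C(C(=O)OC)=C/C(=O)OC | intermediate
10 | 1-(trimethylsilyl) 2,3-dimethyl (1R,2S)-6,7-dimethoxy-1,2-dihydronaphthalene-1,2,3-tricarboxylate | COC(=O)C1=Cc2cc(OC)c(OC)cc2[C@H](C(=O)O[Si](C)(C)C)[C@@H]1C(=O)OC | intermediate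
11 | (1R,2S)-6,7-dimethoxy-2,3-bis(methoxycarbonyl)-1,2-dihydronaphthalene-1-carboxylic acid (C1 and C2 carboxyl groups cis) | COC(=O)C1=Cc2cc(OC)c(OC)cc2[C@H](C(=O)O)[C@@H]1C(=O)OC | intermediate
12 | 1-(1,3-dioxoisoindolin-2-yl) 2,3-dimethyl (1R,2S)-6,7-dimethoxy-1,2-dihydronaphthalene-1,2,3-tricarboxylate | COC(=O)C1=Cc2cc(OC)c(OC)cc2[C@H](C(=O)ON2C(=O)c3ccccc3C2=O)[C@@H]1C(=O)OC | intermediate
13 | methyl acetoacetate | CC(=O)CC(=O)OC | starting material
14 | dimethyl oxalate | COC(=O)C(=O)OC | starting material
15 | dimethyl 2,4-dioxohexanedioate | COC(=O)C(=O)CC(=O)CC(=O)OC | intermediate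
16 | methyl 4-hydroxy-2-oxo-2H-pyran-6-carboxylate | COC(=O)c1cc(O)cc(=O)o1 | intermediate
17 | methyl 4-bromo-2-oxo-2H-pyran-6-carboxylate | COC(=O)c1cc(Br)cc(=O)o1 | intermediate
18 | dimethyl (1R,2S)-6,7-dimethoxy-1-[6-(methoxycarbonyl)-2-oxo-2H-pyran-4-yl]-1,2-dihydronaphthalene-2,3-dicarboxylate (1,2-trans) | COC(=O)C1=Cc2cc(OC)c(OC)cc2[C@@H](c2cc(C(=O)OC)oc(=O)c2)[C@@H]1C(=O)OC | intermediate
19 | (1R,2S)-1-(6-carboxy-2-oxo-2H-pyran-4-yl)-6,7-dihydroxy-1,2-dihydronaphthalene-2,3-dicarboxylic acid | O=C(O)C1=Cc2cc(O)c(O)cc2[C@@H](c2cc(C(=O)O)oc(=O)c2)[C@@H]1C(=O)O | target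

**Step count and risks**

Total steps: 11 (steps 8 and 9 form the pyranone branch). Longest linear sequence: 9 steps (1–7, 10, 11).

Steps most likely to fail:

1. Step 6 (key step). The boat-shaped transition state is stiffened by the fused benzene ring, so the shift may be slower than decomposition of the silyl ketene acetal. The amide base may also deprotonate the carbinol carbon or add to the diester. Fallback: the sigmatropic step is replaced by its polar counterpart, setting out from 8 and coming back at 11. With KN(SiMe3)2 (1.0 equiv) and 18-crown-6 in THF at −78 → −20 °C and no silyl chloride, the potassium enolate should close ring B by intramolecular conjugate addition to C2 followed by expulsion of the lactone carboxylate from C4 (SN2′-type closure). This gives the carboxylate of 11 directly and then 11 on a cold acidic quench. Only the rotamer that aligns the C–O bond with the developing carbanion can collapse, so the same (2S) centre is expected, but this must be checked against material from the silyl route. This fallback makes no compound outside the list (F0).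

2. Step 10. The C1 radical or the C1–nickel species may lose the C2 hydrogen and aromatise to the naphthalene. Capture may occur on the wrong face, or the bromopyranone may be consumed by reductive homocoupling. Fallback: the bond is made by two-electron cross-coupling of a defined C1 boronate, setting out from 12 and coming back at 18.
   - Light-driven decarboxylative borylation of 12 (bis(catecholato)diboron, DMA, blue light) should give, anti to the C2 ester, dimethyl (1S,2S)-1-(1,3,2-benzodioxaborol-2-yl)-6,7-dimethoxy-1,2-dihydronaphthalene-2,3-dicarboxylate F4.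
   - Exchange with pinacol (Et3N, briefly) gives dimethyl (1S,2S)-6,7-dimethoxy-1-(4,4,5,5-tetramethyl-1,3,2-dioxaborolan-2-yl)-1,2-dihydronaphthalene-2,3-dicarboxylate F5.
   - Stereoretentive Suzuki–Miyaura coupling of this secondary benzylic boronate with 17 (Pd(PPh3)4, Ag2O, DME, 80 °C) gives 18.

3. Step 5. Divalent palladium may trigger acyloxy migration or ionisation of the propargylic, benzylic lactone. Methanol may open the lactone, cyclised furanone by-products may form, or the (Z)-diester may drift to (E). Fallback: the second ester is introduced without carbonylating a terminal alkyne, setting out from 3 and coming back at 8.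
   - Alkynylation of 3 with methyl propiolate under the zinc–ProPhenol conditions of step 3 gives methyl (4S)-4-[4,5-dimethoxy-2-(2-methoxy-2-oxoethyl)phenyl]-4-hydroxybut-2-ynoate F1.
   - Lactonisation with PPTS gives methyl 3-[(1S)-6,7-dimethoxy-3-oxoisochroman-1-yl]prop-2-ynoate F2.
   - Anti addition of HI (NaI, AcOH, 70 °C) puts iodine on the carbon next to the lactone and cis to the ester, giving methyl (2Z)-3-[(1R)-6,7-dimethoxy-3-oxoisochroman-1-yl]-3-iodoprop-2-enoate F3.
   - Methoxycarbonylation of the C–I bond with retention (Pd(PPh3)4, CO 1 atm, MeOH, Et3N, 50 °C, short contact with zerovalent palladium) gives 8.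

Further compounds
F1 | step 5 | methyl (4S)-4-[4,5-dimethoxy-2-(2-methoxy-2-oxoethyl)phenyl]-4-hydroxybut-2-ynoate | COC(=O)Cc1cc(OC)c(OC)cc1[C@@H](O)C#CC(=O)OC
F2 | step 5 | methyl 3-[(1S)-6,7-dimethoxy-3-oxoisochroman-1-yl]prop-2-ynoate | O=C1Cc2cc(OC)c(OC)cc2[C@@H](O1)C#CC(=O)OC
F3 | step 5 | methyl (2Z)-3-[(1R)-6,7-dimethoxy-3-oxoisochroman-1-yl]-3-iodoprop-2-enoate | O=C1Cc2cc(OC)c(OC)cc2[C@@H](O1)/C(I)=C/C(=O)OC
F4 | step 10 | dimethyl (1S,2S)-1-(1,3,2-benzodioxaborol-2-yl)-6,7-dimethoxy-1,2-dihydronaphthalene-2,3-dicarboxylate | COC(=O)C1=Cc2cc(OC)c(OC)cc2[C@@H](B2Oc3ccccc3O2)[C@@H]1C(=O)OC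
F5 | step 10 | dimethyl (1S,2S)-6,7-dimethoxy-1-(4,4,5,5-tetramethyl-1,3,2-dioxaborolan-2-yl)-1,2-dihydronaphthalene-2,3-dicarboxylate | COC(=O)C1=Cc2cc(OC)c(OC)cc2[C@@H](B2OC(C)(C)C(C)(C)O2)[C@@H]1C(=O)OC
F0 | step 6 | none | none
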